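The route rests on cutting the C3–C4 bond of ring A (eudesmane numbering). Because C4 carries only C3, C5 and the C15 methyl, it can be the central carbon of a 1,1-disubstituted allene (C5=C4=C15H2) on a preformed ring B, which has no alkene geometry to control. A nickel-catalysed reductive allene–aldehyde cyclisation then joins the C3 aldehyde to C4, closes ring A, leaves the tetrasubstituted C4=C5 alkene, turns C15 into the methyl group and sets the C3 carbinol in one operation. The precursor is a cyclohexane with the vinylidene at C5, quaternary C10 bearing a 3-oxopropyl arm and a ketal at C8; C7 and C8 are functionalised afterwards under decalin control.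

Key step: step 5

Numbering: eudesmane numbering is used for the target and the bicyclic intermediates (ring A: C1–C5, C10; ring B: C5–C10; C14 = methyl on C10, C15 = methyl on C4, C11–C13 = acrylate unit on C7; β = face of the C10 methyl). Monocyclic intermediates carry spiro-ketal locants, in which C7 is the later C10 and C8 the later C5.

Assumption: (±)-7-methyl-1,4-dioxaspiro[4.5]decan-8-one and 2-bromo-3,3-diethoxyprop-1-ene are taken as catalogue chemicals.

Step 1
Reactants: 1 (±)-7-methyl-1,4-dioxaspiro[4.5]decan-8-one; 2 (R)-1-phenylethylamine; 3 acrylonitrile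
Product: 6 3-[(7R)-7-methyl-8-oxo-1,4-dioxaspiro[4.5]decan-7-yl]propanenitrile, via imine 4 (not isolated), via cyanoethylated imine 5 (not isolated)
Conditions: 2 (1.05 equiv), TsOH (cat.), toluene, reflux, Dean–Stark; then 3, THF, 50 °C; then 20 % aq. AcOH, 20 °C
Reagents that add atoms: water, O
Why: Deracemising Michael addition of a chiral imine, in which 4 reacts through its more substituted secondary enamine tautomer on the face away from the phenyl group of the auxiliary, which should set the quaternary centre as 7R (C10 of the target), and mild acid hydrolysis then returns the ketone and the amine.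

Step 2
Reactants: 6 3-[(7R)-7-methyl-8-oxo-1,4-dioxaspiro[4.5]decan-7-yl]propanenitrile; 7 ethynylmagnesium bromide
Product: 9 (7R)-7-(2-cyanoethyl)-8-ethynyl-7-methyl-1,4-dioxaspiro[4.5]decan-8-yl methyl carbonate (C8 epimers), via magnesium alkoxide 8 (not isolated)
Conditions: 7 (1.5 equiv), THF, 0 → 20 °C; then ClCO2Me, 0 °C
Reagents that add atoms: methyl chloroformate, COC(=O)Cl
Why: 1,2-Addition of an acetylide to the hindered α-quaternary ketone (the nitrile is far less electrophilic) and O-acylation of the alkoxide in the same flask, the new carbinol centre being removed in step 3 so that its configuration does not matter.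

Step 3
Reactants: 9 (7R)-7-(2-cyanoethyl)-8-ethynyl-7-methyl-1,4-dioxaspiro[4.5]decan-8-yl methyl carbonate
Product: 10 3-[(7R)-8-ethenylidene-7-methyl-1,4-dioxaspiro[4.5]decan-7-yl]propanenitrile
Conditions: Pd2(dba)3·CHCl3 (2.5 mol %), PBu3 (10 mol %), HCO2NH4 (2 equiv), THF, 25 °C
Reagents that add atoms: none
Why: Palladium-catalysed SN2′ hydrogenolysis of a tertiary propargylic carbonate by formate, in which zerovalent palladium ionises the carbonate to an allenylpalladium species that takes hydride from formate (loss of CO2) and reductively eliminates the terminal 1,1-disubstituted allene, as is known for 17-ethynyl-17-carbonates of steroids that are flanked by a quaternary carbon in the same way.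

Step 4
Reactants: 10 3-[(7R)-8-ethenylidene-7-methyl-1,4-dioxaspiro[4.5]decan-7-yl]propanenitrile
Product: 11 3-[(7R)-8-ethenylidene-7-methyl-1,4-dioxaspiro[4.5]decan-7-yl]propanal
Conditions: i-Bu2AlH (1.2 equiv), toluene, −78 °C; then aq. tartaric acid, 0 °C
Reagents that add atoms: water, O
Why: Partial reduction of the nitrile with i-Bu2AlH stops at the N-aluminated aldimine, which hydrolyses to the aldehyde on work-up, while the allene and the ketal are inert at −78 °C.

Step 5
Reactants: 11 3-[(7R)-8-ethenylidene-7-methyl-1,4-dioxaspiro[4.5]decan-7-yl]propanal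
Product: 13 (3S,10R)-3β-hydroxy-11,12,13-trinoreudesm-4-en-8-one ethylene ketal, via triethylsilyl ether 12 (not isolated)
Conditions: Ni(cod)2 (10 mol %), IPr·HCl (10 mol %), KOt-Bu (10 mol %), Et3SiH (2 equiv), THF, 20 °C; then Bu4NF, THF, 0 °C (IPr = 1,3-bis(2,6-diisopropylphenyl)imidazol-2-ylidene)
Reagents that add atoms: triethylsilane, CC[SiH](CC)CC (its silicon is held by 12 only)
Why: A zerovalent nickel–carbene complex binds the aldehyde and the terminal C4=C15 π bond of the allene, whose lobes lie in the plane of the C5 substituents and so point at the 3-oxopropyl arm on C10; oxidative cyclisation joins C3 to the central allene carbon C4 in a five-membered oxanickelacycle (Ni–O–C3–C4–C15), σ-bond metathesis with Et3SiH puts silicon on oxygen and hydride on nickel, and C–H reductive elimination at C15 creates the C4 methyl group while the untouched allene π bond remains as the tetrasubstituted C4=C5 alkene. The closest known reaction type is the nickel/carbene/silane reductive coupling of allenes with aldehydes, which forms the C–C bond at the central allene carbon and gives allylic silyl ethers, run here intramolecularly. Ring A closes as a six-membered ring, exo to the reacting C4=C15 bond and endo to the retained C4=C5 bond; a bond to C15 would need a seven-membered ring and a bond to C5 a nickel–tertiary-carbon bond next to quaternary C10. The new C3 centre is controlled by C10: the metallacycle holds the C3–O bond in the plane of the forming alkene (pseudo-equatorial), and the half-chair that keeps the C10 methyl axial on ring B then places oxygen on the β face (3S). The step needs ring closure to outrun aldehyde hydrosilylation and allene oligomerisation, which the six-membered tether secures, and hydride delivery to C15 only, which the in-plane σ-bonded nickelacycle secures because it cannot become a π-allyl without opening. Fluoride work-up frees the alcohol.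

Step 6
Reactants: 13 (3S,10R)-3β-hydroxy-11,12,13-trinoreudesm-4-en-8-one ethylene ketal
Product: 14 (3S,10R)-8,8-(ethylenedioxy)-11,12,13-trinoreudesm-4-en-3β-yl 2-methylpropanoate
Conditions: i-PrCOCl, pyridine, DMAP (cat.), CH2Cl2, 0 → 20 °C
Reagents that add atoms: 2-methylpropanoyl chloride, CC(C)C(=O)Cl
Why: DMAP-catalysed acylation of the secondary allylic alcohol with retention at C3, which also protects the acid-labile allylic carbinol before the ketal is removed.

Step 7
Reactants: 14 (3S,10R)-8,8-(ethylenedioxy)-11,12,13-trinoreudesm-4-en-3β-yl 2-methylpropanoate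
Product: 15 (3S,10R)-8-oxo-11,12,13-trinoreudesm-4-en-3β-yl 2-methylpropanoate
Conditions: pyridinium tosylate (0.2 equiv), acetone/H2O 5:1, 50 °C
Reagents that add atoms: water, O
Why: Acid-catalysed hydrolysis (transketalisation into acetone) of the dioxolane under conditions mild enough for the allylic ester.

Step 8
Reactants: 15 (3S,10R)-8-oxo-11,12,13-trinoreudesm-4-en-3β-yl 2-methylpropanoate; 16 2-bromo-3,3-diethoxyprop-1-ene
Product: 17 (3S,7R,10R)-12,12-diethoxy-8-oxoeudesma-4,11(13)-dien-3β-yl 2-methylpropanoate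
Conditions: Pd2(dba)3 (2.5 mol %), P(t-Bu)3 (6 mol %), LiN(SiMe3)2 (2.2 equiv), toluene, 20 → 50 °C; AcOH quench at −78 °C
Reagents that add atoms: none
Why: Palladium-catalysed α-alkenylation of a ketone enolate, in which the lithium enolate forms at the less hindered C7 methylene (C9 is neopentylic), couples with the alkenylpalladium bromide from 16 by reductive elimination, and the still enolisable C7 centre is set as the equatorial 7β epimer (7R) by axial protonation on quench, which is also the thermodynamically favoured epimer.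

Step 9
Reactants: 17 (3S,7R,10R)-12,12-diethoxy-8-oxoeudesma-4,11(13)-dien-3β-yl 2-methylpropanoate
Product: 18 (3S,7R,8R,10R)-12,12-diethoxy-8β-hydroxyeudesma-4,11(13)-dien-3β-yl 2-methylpropanoate
Conditions: LiBH(s-Bu)3, THF, −78 °C; then H2O2, pH 7 buffer, 0 °C
Reagents that add atoms: none
Why: Reduction with a bulky trialkylborohydride, in which hydride attacks the C8 carbonyl from the equatorial α face, away from the axial C10 methyl group, to give the axial 8β alcohol (8R) cis to the C7 substituent.

Step 10
Reactants: 18 (3S,7R,8R,10R)-12,12-diethoxy-8β-hydroxyeudesma-4,11(13)-dien-3β-yl 2-methylpropanoate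
Product: 19 (3S,7R,8R,10R)-8β-acetoxy-12,12-diethoxyeudesma-4,11(13)-dien-3β-yl 2-methylpropanoate
Conditions: Ac2O, Et3N, DMAP (cat.), CH2Cl2, 20 °C
Reagents that add atoms: acetic anhydride, CC(=O)OC(C)=O
Why: DMAP-catalysed acetylation of the axial alcohol, done while C12 is still an acetal so that the cis 8-hydroxy group can never lactonise onto a C12 ester.

Step 11
Reactants: 19 (3S,7R,8R,10R)-8β-acetoxy-12,12-diethoxyeudesma-4,11(13)-dien-3β-yl 2-methylpropanoate
Product: 20 (3S,7R,8R,10R)-8β-acetoxy-12-oxoeudesma-4,11(13)-dien-3β-yl 2-methylpropanoate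
Conditions: oxalic acid (aq.), THF, 20 °C
Reagents that add atoms: water, O
Why: Mild acid hydrolysis of the diethyl acetal releases the α-methylene aldehyde, while the acetate, the allylic isobutyrate and the non-enolisable C7 centre are untouched.

Step 12
Reactants: 20 (3S,7R,8R,10R)-8β-acetoxy-12-oxoeudesma-4,11(13)-dien-3β-yl 2-methylpropanoate
Product: 21 (3S,7R,8R,10R)-8β-acetoxy-3β-(2-methylpropanoyloxy)eudesma-4,11(13)-dien-12-oic acid
Conditions: NaClO2, NaH2PO4, 2-methyl-2-butene, t-BuOH/H2O, 0 → 20 °C
Reagents that add atoms: sodium chlorite, [Na+].[O-]Cl=O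
Why: Pinnick oxidation of the enal to the carboxylic acid, with 2-methyl-2-butene taking up the hypochlorous acid that would otherwise attack the alkenes.

Step 13
Reactants: 21 (3S,7R,8R,10R)-8β-acetoxy-3β-(2-methylpropanoyloxy)eudesma-4,11(13)-dien-12-oic acid
Product: 22 methyl (3S,7R,8R,10R)-8β-acetoxy-3β-(2-methylpropanoyloxy)eudesma-4,11(13)-dien-12-oate (CNP0127901.1)
Conditions: Me3SiCHN2, toluene/MeOH 4:1, 0 °C
Reagents that add atoms: trimethylsilyldiazomethane, C[Si](C)(C)C=[N+]=[N-]
Why: O-Methylation of the carboxylic acid by trimethylsilyldiazomethane in methanol under neutral conditions, which avoids ester exchange and conjugate addition to the acrylate.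

Compound list

1 | (±)-7-methyl-1,4-dioxaspiro[4.5]decan-8-one | CC1CC2(CCC1=O)OCCO2 | starting material
2 | (R)-1-phenylethylamine | C[C@@H](N)c1ccccc1 | starting material
3 | acrylonitrile | C=CC#N | starting material
4 | N-[(1R)-1-phenylethyl]imine of 1 (epimers at C7) | CC1CC2(CCC1=N[C@H](C)c3ccccc3)OCCO2 | intermediate
5 | (7R)-7-(2-cyanoethyl)-7-methyl-N-[(1R)-1-phenylethyl]-1,4-dioxaspiro[4.5]decan-8-imine | N#CCC[C@]1(C)CC2(CCC1=N[C@H](C)c3ccccc3)OCCO2 | intermediate
6 | 3-[(7R)-7-methyl-8-oxo-1,4-dioxaspiro[4.5]decan-7-yl]propanenitrile | N#CCC[C@]1(C)CC2(CCC1=O)OCCO2 | intermediate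
7 | ethynylmagnesium bromide | C#C[Mg]Br | starting material
8 | bromomagnesium alkoxide of 3-[(7R)-8-ethynyl-8-hydroxy-7-methyl-1,4-dioxaspiro[4.5]decan-7-yl]propanenitrile (C8 epimers) | N#CCC[C@]1(C)CC2(CCC1(O[Mg]Br)C#C)OCCO2 | intermediate
9 | (7R)-7-(2-cyanoethyl)-8-ethynyl-7-methyl-1,4-dioxaspiro[4.5]decan-8-yl methyl carbonate (C8 epimers) | N#CCC[C@]1(C)CC2(CCC1(OC(=O)OC)C#C)OCCO2 | intermediate
10 | 3-[(7R)-8-ethenylidene-7-methyl-1,4-dioxaspiro[4.5]decan-7-yl]propanenitrile | N#CCC[C@]1(C)CC2(CCC1=C=C)OCCO2 | intermediate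
11 | 3-[(7R)-8-ethenylidene-7-methyl-1,4-dioxaspiro[4.5]decan-7-yl]propanal | O=CCC[C@]1(C)CC2(CCC1=C=C)OCCO2 | intermediate
12 | triethylsilyl ether of 13 | C1CC2=C(C)[C@@H](O[Si](CC)(CC)CC)CC[C@]2(C)CC13OCCO3 | intermediate
13 | (3S,10R)-3β-hydroxy-11,12,13-trinoreudesm-4-en-8-one ethylene ketal (4,10-dimethyl-Δ4-octalin core, dioxolane at C8) | C1CC2=C(C)[C@@H](O)CC[C@]2(C)CC13OCCO3 | intermediate
14 | (3S,10R)-8,8-(ethylenedioxy)-11,12,13-trinoreudesm-4-en-3β-yl 2-methylpropanoate | C1CC2=C(C)[C@@H](OC(=O)C(C)C)CC[C@]2(C)CC13OCCO3 | intermediate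
15 | (3S,10R)-8-oxo-11,12,13-trinoreudesm-4-en-3β-yl 2-methylpropanoate | C1CC2=C(C)[C@@H](OC(=O)C(C)C)CC[C@]2(C)CC1=O | intermediate
16 | 2-bromo-3,3-diethoxyprop-1-ene | C=C(Br)C(OCC)OCC | starting material
17 | (3S,7R,10R)-12,12-diethoxy-8-oxoeudesma-4,11(13)-dien-3β-yl 2-methylpropanoate | C=C(C(OCC)OCC)[C@H]1CC2=C(C)[C@@H](OC(=O)C(C)C)CC[C@]2(C)CC1=O | intermediate
18 | (3S,7R,8R,10R)-12,12-diethoxy-8β-hydroxyeudesma-4,11(13)-dien-3β-yl 2-methylpropanoate | C=C(C(OCC)OCC)[C@H]1CC2=C(C)[C@@H](OC(=O)C(C)C)CC[C@]2(C)C[C@H]1O | intermediate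
19 | (3S,7R,8R,10R)-8β-acetoxy-12,12-diethoxyeudesma-4,11(13)-dien-3β-yl 2-methylpropanoate | C=C(C(OCC)OCC)[C@H]1CC2=C(C)[C@@H](OC(=O)C(C)C)CC[C@]2(C)C[C@H]1OC(C)=O | intermediate
20 | (3S,7R,8R,10R)-8β-acetoxy-12-oxoeudesma-4,11(13)-dien-3β-yl 2-methylpropanoate | C=C(C=O)[C@H]1CC2=C(C)[C@@H](OC(=O)C(C)C)CC[C@]2(C)C[C@H]1OC(C)=O | intermediate
21 | (3S,7R,8R,10R)-8β-acetoxy-3β-(2-methylpropanoyloxy)eudesma-4,11(13)-dien-12-oic acid | C=C(C(=O)O)[C@H]1CC2=C(C)[C@@H](OC(=O)C(C)C)CC[C@]2(C)C[C@H]1OC(C)=O | intermediate
22 | methyl (3S,7R,8R,10R)-8β-acetoxy-3β-(2-methylpropanoyloxy)eudesma-4,11(13)-dien-12-oate (CNP0127901.1) | C=C(C(=O)OC)[C@H]1CC2=C(C)[C@@H](OC(=O)C(C)C)CC[C@]2(C)C[C@H]1OC(C)=O | target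

Total step count: 13. Longest linear sequence: 13 steps from 1 (2, 3, 7 and 16 are bought).

Steps most likely to fail

Step 5. The oxidative cyclisation may engage the wrong allene π bond, aldehyde hydrosilylation or allene oligomerisation may outrun ring closure, or the facial selectivity at C3 may be poor. The fallback makes the same C3–C4 bond by an intramolecular Friedel–Crafts-type acylation of an alkene; it sets out from 6 and comes back at 13. Keto nitrile 6 is treated with Ph3P=CHCH3 (KOt-Bu, toluene, 90 °C) to give 3-[(7R)-8-ethylidene-7-methyl-1,4-dioxaspiro[4.5]decan-7-yl]propanenitrile F1 (either alkene geometry serves). Basic hydrolysis (KOH, ethylene glycol/H2O, 120 °C) gives the corresponding propanoic acid F2. The acid chloride ((COCl)2, DMF cat.) is cyclised with SnCl4 at −78 °C: the acylium ion attacks C4 in a 6-endo mode and leaves the tertiary C5 cation. Loss of HCl and an acidic work-up that also removes the ketal give (10R)-11,12,13-trinoreudesm-4-ene-3,8-dione F3. The saturated C8 ketone is ketalised selectively over the enone (ethylene glycol, TsOH, benzene, reflux) to the 8-ethylene ketal F4. Luche reduction (NaBH4, CeCl3·7H2O, MeOH, −78 °C) delivers hydride to the α face, anti to the C10 methyl, and gives 13. If only the C3 selectivity of step 5 fails, the epimer mixture of 13 is oxidised with MnO2 to the same enone F4 and reduced likewise.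

Step 8. Enolisation may go toward C9, the ketone may be alkenylated twice, the new double bond may move into conjugation with the ketone, the alkenylpalladium intermediate may lose ethoxide, or zerovalent palladium may ionise the allylic ester. The fallback brings in C11 and C12 as an allyl group and C13 by a separate methylenation; it sets out from 15 and comes back at 20. The kinetic lithium enolate of 15 (LiN(i-Pr)2, THF, −78 °C) is alkylated with allyl bromide and equilibrated with DBU to the 7β-allyl ketone F5. LiBH(s-Bu)3 at −78 °C gives the 7β-allyl 8β-alcohol F6, and Ac2O/DMAP gives the 7β-allyl 8β-acetate F7. Lemieux–Johnson cleavage (OsO4 cat., NaIO4, 2,6-lutidine, dioxane/H2O) of the monosubstituted alkene, in preference to the hindered tetrasubstituted one, gives the 8β-acetoxy 7β-(2-oxoethyl) compound F8. Mannich-type α-methylenation (aq. CH2O, pyrrolidine, propanoic acid, i-PrOH, 45 °C) gives enal 20.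

Step 3. Hydride may be delivered to the propargylic carbon instead of the alkyne terminus, or β-hydride loss to an enyne may compete. The fallback builds the allene by the Doering–LaFlamme sequence (Skattebøl rearrangement); it sets out from 6 and comes back at 10, replacing steps 2 and 3. Wittig methylenation of 6 (Ph3P=CH2, THF, reflux) gives 3-[(7R)-7-methyl-8-methylidene-1,4-dioxaspiro[4.5]decan-7-yl]propanenitrile F9. Dibromocarbene addition (CHBr3, KOt-Bu, pentane, 0 °C) gives the spiro gem-dibromocyclopropane F10. Bromine–lithium exchange with MeLi (Et2O, −78 °C) and opening of the cyclopropylidene carbenoid give allene 10.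

Further compounds

F1 | step 5 | 3-[(7R)-8-ethylidene-7-methyl-1,4-dioxaspiro[4.5]decan-7-yl]propanenitrile (E/Z) | N#CCC[C@]1(C)CC2(CCC1=CC)OCCO2
F2 | step 5 | 3-[(7R)-8-ethylidene-7-methyl-1,4-dioxaspiro[4.5]decan-7-yl]propanoic acid (E/Z) | OC(=O)CC[C@]1(C)CC2(CCC1=CC)OCCO2
F3 | step 5 | (10R)-11,12,13-trinoreudesm-4-ene-3,8-dione | C1CC2=C(C)C(=O)CC[C@]2(C)CC1=O
F4 | step 5 | (10R)-11,12,13-trinoreudesm-4-ene-3,8-dione 8-ethylene ketal | C1CC2=C(C)C(=O)CC[C@]2(C)CC13OCCO3
F5 | step 8 | (3S,10R)-7β-allyl-8-oxo-11,12,13-trinoreudesm-4-en-3β-yl 2-methylpropanoate | C=CC[C@H]1CC2=C(C)[C@@H](OC(=O)C(C)C)CC[C@]2(C)CC1=O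
F6 | step 8 | (3S,8R,10R)-7β-allyl-8β-hydroxy-11,12,13-trinoreudesm-4-en-3β-yl 2-methylpropanoate | C=CC[C@H]1CC2=C(C)[C@@H](OC(=O)C(C)C)CC[C@]2(C)C[C@H]1O
F7 | step 8 | (3S,8R,10R)-8β-acetoxy-7β-allyl-11,12,13-trinoreudesm-4-en-3β-yl 2-methylpropanoate | C=CC[C@H]1CC2=C(C)[C@@H](OC(=O)C(C)C)CC[C@]2(C)C[C@H]1OC(C)=O
F8 | step 8 | (3S,8R,10R)-8β-acetoxy-7β-(2-oxoethyl)-11,12,13-trinoreudesm-4-en-3β-yl 2-methylpropanoate | O=CC[C@H]1CC2=C(C)[C@@H](OC(=O)C(C)C)CC[C@]2(C)C[C@H]1OC(C)=O
F9 | step 3 | 3-[(7R)-7-methyl-8-methylidene-1,4-dioxaspiro[4.5]decan-7-yl]propanenitrile | N#CCC[C@]1(C)CC2(CCC1=C)OCCO2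
F10 | step 3 | spiro gem-dibromocyclopropane from F9 (1,1-dibromocyclopropane spiro-fused at the former C8; epimers at the spiro carbon) | N#CCC[C@]1(C)CC2(CCC13CC3(Br)Br)OCCO2
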